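**Retrosynthetic overview**

1. The plan rests on ring B (cyclohexane C1'–C6': C1' tertiary carbinol bearing ring A, C4' C(Me)Cl, C5' CHBr), where bromine is trans and chlorine cis to the C1' oxygen. This is the diequatorial bromochloride that anti (diaxial) addition to a C4'=C5' alkene cannot give once C1' carries the large ring A. Ring A is the cyclopentane C1 (CHOH), C2 (quaternary, methyl, bonded to C1'), C3 (CMe2), C4 (CHBr), C5 (CH2).
2. Ring A is dismantled first: C4–Br from a 3-bromocyclopent-2-enol (hydrogen-atom-transfer hydrogenation after Luche reduction), the C1–C5 bond from an intramolecular aldol, and the C2–C3 bond with the C2 stereocentre from a chirality-transferring Ireland–Claisen rearrangement. All ring A carbons grow from the C1' ester carbon.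
3. The ring B bromochloride comes from chloride opening, with retention, of a temporary C1'–O–C4' bridge. The bridged 7-oxabicyclo[2.2.1]heptane comes from transannular bromoetherification of methyl (R)-1-hydroxy-4-methylcyclohex-3-ene-1-carboxylate.
4. That hydroxy ester comes from an enantioselective Diels–Alder reaction of isoprene with 2-(benzoyloxy)acrolein, itself made from 2,2-dimethyl-1,3-dioxan-5-one.
5. Order of ring formation: ring B carbocycle (Diels–Alder), oxygen bridge (closed, later opened), ring A (aldol).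

Key step: step 6

Assumption: the D,D-configured ammonium catalyst of step 3 is taken to give the (R)-configured Diels–Alder adduct with isoprene; should the facial sense prove opposite, its L,L-antipode is used and nothing else in the route changes.

**Route**

Step 1
Reactants: 1 2,2-dimethyl-1,3-dioxan-5-one
Product: 2 2,2-dimethyl-4H-1,3-dioxin-5-yl benzoate
Conditions: BzCl, Et3N, DMAP (cat.), CH2Cl2, 0 °C to rt
Reagents that add atoms: benzoyl chloride, O=C(Cl)c1ccccc1
Why: O-acylation of the amine-generated enolate of the α,α'-dialkoxy ketone is a standard enol ester formation and should give the enol benzoate.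

Step 2
Reactants: 2 2,2-dimethyl-4H-1,3-dioxin-5-yl benzoate
Product: 3 2-(benzoyloxy)acrolein (3-oxoprop-1-en-2-yl benzoate)
Conditions: PhMe, 110 °C
Reagents that add atoms: none
Why: a thermal retro-hetero-Diels–Alder reaction of the 4H-1,3-dioxin should expel acetone and unmask the 2-acyloxyacrolein.

Step 3
Reactants: 3 2-(benzoyloxy)acrolein; 4 isoprene (2-methylbuta-1,3-diene)
Product: 5 (R)-1-formyl-4-methylcyclohex-3-en-1-yl benzoate
Conditions: triamine derived from H-D-Phe-D-Leu-N(CH2)4 by reduction of both amide carbonyls to CH2 (10 mol%), C6F5SO3H (27.5 mol%), EtNO2, rt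
Reagents that add atoms: none
Why: an organocatalytic Diels–Alder reaction through the iminium salt of the chiral primary ammonium catalyst should shield one face of the α-acyloxyacrolein and set C1' as R, while bonding of the more nucleophilic isoprene terminus to the β-carbon gives the 1,4-("para") adduct.

Step 4
Reactants: 5 (R)-1-formyl-4-methylcyclohex-3-en-1-yl benzoate
Product: 6 (R)-1-(benzoyloxy)-4-methylcyclohex-3-ene-1-carboxylic acid
Conditions: NaClO2, NaH2PO4, 2-methylbut-2-ene, t-BuOH/H2O, 0 °C to rt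
Reagents that add atoms: sodium chlorite, [Na+].[O-]Cl=O
Why: Pinnick oxidation should convert the non-enolisable aldehyde to the acid without touching the trisubstituted alkene (hypochlorite is scavenged), and recrystallisation of this acid is the planned point for enantiomeric enrichment.

Step 5
Reactants: 6 (R)-1-(benzoyloxy)-4-methylcyclohex-3-ene-1-carboxylic acid
Product: 8 methyl (R)-1-hydroxy-4-methylcyclohex-3-ene-1-carboxylate, via benzoate methyl ester 7 (not isolated)
Conditions: Me3SiCHN2, PhMe/MeOH, 0 °C; then K2CO3, MeOH, rt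
Reagents that add atoms: (trimethylsilyl)diazomethane, C[Si](C)(C)C=[N+]=[N-]
Why: diazoalkane esterification followed in the same flask by base-catalysed methanolysis (transesterification) of the tertiary benzoate, which is activated by the neighbouring ester, should release the hydroxy ester and methyl benzoate.

Step 6
Reactants: 8 methyl (R)-1-hydroxy-4-methylcyclohex-3-ene-1-carboxylate; 9 N-bromosuccinimide
Product: 10 methyl (1R,3S,4S)-3-bromo-4-methyl-7-oxabicyclo[2.2.1]heptane-1-carboxylate (bromine endo, anti to the oxygen bridge)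
Conditions: NBS, CH2Cl2, 0 °C to rt, dark
Reagents that add atoms: N-bromosuccinimide (9), O=C1CCC(=O)N1Br
Why: Br+ transfer from NBS to the C4'=C5' alkene is reversible and not face-selective, but only the bromonium ion lying opposite the C1' hydroxyl can collapse, the hydroxyl adding across the ring to the tertiary C4' through the boat conformer; this is the halo-etherification known for 4-methylcyclohex-3-en-1-ols of the terpinen-4-ol type. The ring closed is the tetrahydrofuran of the 7-oxabicyclo[2.2.1]heptane, formed in a transannular 5-exo mode with Markovnikov regiochemistry, together with the C5'–Br bond. C4' is fixed because the tethered oxygen can reach it only from its own face, and C5' because bromonium opening is anti, so bromine ends endo and trans to the bridge; both are relayed from the C1' centre set in step 3. The step needs capture by the hydroxyl in preference to the ester carbonyl (which could close a bicyclo[2.2.2] lactone from the other bromonium ion) and to external nucleophiles. A neutral hydroxyl closing a five-membered ring with no dealkylation required, a non-nucleophilic solvent and the absence of acid should secure this.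

Step 7
Reactants: 10 methyl (1R,3S,4S)-3-bromo-4-methyl-7-oxabicyclo[2.2.1]heptane-1-carboxylate
Product: 11 methyl (1R,3S,4S)-3-bromo-4-chloro-1-hydroxy-4-methylcyclohexane-1-carboxylate
Conditions: TiCl4, CH2Cl2, −78 to −30 °C; then aq. NaHCO3
Reagents that add atoms: titanium tetrachloride, Cl[Ti](Cl)(Cl)Cl
Why: Proposed new method: TiCl4 chelated between the ester carbonyl and the bridging oxygen should ionise only the C4'–O bond (a C1' cation would sit α to the ester), the antiperiplanar endo bromine assisting so that a bridged bromonium/tertiary cation results, which chloride from the titanium-ate complex opens at the tertiary C4' on the face the oxygen has left, giving chlorine in place of oxygen with retention (Cl cis and Br trans to the C1' hydroxyl); the closest known reactions are the Lewis-acid halide cleavage of tertiary ethers and 7-oxabicyclo[2.2.1]heptanes and solvolyses with neighbouring-bromine participation.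

Step 8
Reactants: 11 methyl (1R,3S,4S)-3-bromo-4-chloro-1-hydroxy-4-methylcyclohexane-1-carboxylate
Product: 12 methyl (1R,3S,4S)-3-bromo-4-chloro-4-methyl-1-[(triethylsilyl)oxy]cyclohexane-1-carboxylate
Conditions: Et3SiOTf, 2,6-lutidine, CH2Cl2, −78 to 0 °C
Reagents that add atoms: triethylsilyl trifluoromethanesulfonate, CC[Si](CC)(CC)OS(=O)(=O)C(F)(F)F
Why: silyl triflate silylation is the standard way to protect a hindered tertiary alcohol, and the silyl ether blocks retro-aldol cleavage at C1' during the later carbonyl chemistry of ring A.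

Step 9
Reactants: 12 methyl (1R,3S,4S)-3-bromo-4-chloro-4-methyl-1-[(triethylsilyl)oxy]cyclohexane-1-carboxylate
Product: 14 1-[(1R,3S,4S)-3-bromo-4-chloro-4-methyl-1-[(triethylsilyl)oxy]cyclohexyl]ethan-1-one, via Weinreb amide 13 (not isolated)
Conditions: MeNH(OMe)·HCl, i-PrMgCl, THF, −20 °C to rt; then MeMgBr, 0 °C to rt
Reagents that add atoms: methylmagnesium bromide, C[Mg]Br
Why: magnesium-amide aminolysis to the Weinreb amide and single Grignard addition through the chelated tetrahedral intermediate (Weinreb ketone synthesis) should give the methyl ketone without over-addition and install the C2 methyl group.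

Step 10
Reactants: 14 1-[(1R,3S,4S)-3-bromo-4-chloro-4-methyl-1-[(triethylsilyl)oxy]cyclohexyl]ethan-1-one
Product: 15 2-[(1R,3S,4S)-3-bromo-4-chloro-4-methyl-1-[(triethylsilyl)oxy]cyclohexyl]pent-3-en-2-ol (mixture of C2 epimers and alkene isomers)
Conditions: CH3CH=CHMgBr, CeCl3, THF, −78 to 0 °C
Reagents that add atoms: prop-1-en-1-ylmagnesium bromide, CC=C[Mg]Br
Why: 1,2-addition of the weakly basic alkenylcerium reagent to the hindered, α-oxygen-activated ketone should outrun enolisation, and neither the new carbinol centre nor the propenyl geometry matters because both are erased in step 11.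

Step 11
Reactants: 15 2-[(1R,3S,4S)-3-bromo-4-chloro-4-methyl-1-[(triethylsilyl)oxy]cyclohexyl]pent-3-en-2-ol
Product: 16 (3E)-4-[(1R,3S,4S)-3-bromo-4-chloro-4-methyl-1-[(triethylsilyl)oxy]cyclohexyl]pent-3-en-2-one
Conditions: [C5H5NH][CrO3Cl] (pyridinium chlorochromate), NaOAc, 4 Å molecular sieves, CH2Cl2, rt
Reagents that add atoms: pyridinium chlorochromate, [O-][Cr](=O)(=O)Cl.c1cc[nH+]cc1
Why: Babler–Dauben oxidative transposition ([3,3] shift of the tertiary allylic chromate ester, then oxidation at the secondary carbon) should give the enone, the chair-like shift placing the bulky ring B substituent trans to the acetyl group (E).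

Step 12
Reactants: 16 (3E)-4-[(1R,3S,4S)-3-bromo-4-chloro-4-methyl-1-[(triethylsilyl)oxy]cyclohexyl]pent-3-en-2-one
Product: 17 (2S,3E)-4-[(1R,3S,4S)-3-bromo-4-chloro-4-methyl-1-[(triethylsilyl)oxy]cyclohexyl]pent-3-en-2-ol
Conditions: (R)-2-methyl-CBS-oxazaborolidine (20 mol%), catecholborane, PhMe, −78 °C
Reagents that add atoms: none
Why: Corey–Bakshi–Shibata reduction is reagent-controlled, and with the trisubstituted alkenyl group as the large and methyl as the small substituent the (R)-catalyst should give the (S)-carbinol, the source of chirality for C2 of ring A.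

Step 13
Reactants: 17 (2S,3E)-4-[(1R,3S,4S)-3-bromo-4-chloro-4-methyl-1-[(triethylsilyl)oxy]cyclohexyl]pent-3-en-2-ol; 18 2-methylpropanoyl chloride
Product: 19 (2S,3E)-4-[(1R,3S,4S)-3-bromo-4-chloro-4-methyl-1-[(triethylsilyl)oxy]cyclohexyl]pent-3-en-2-yl 2-methylpropanoate
Conditions: i-PrCOCl, pyridine, DMAP (cat.), CH2Cl2, 0 °C to rt
Reagents that add atoms: 2-methylpropanoyl chloride (18), CC(C)C(Cl)=O
Why: DMAP-catalysed acylation of the unhindered secondary allylic alcohol proceeds with retention at the carbinol carbon and brings in C3, its two methyl groups and C4.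

Step 14
Reactants: 19 (2S,3E)-4-[(1R,3S,4S)-3-bromo-4-chloro-4-methyl-1-[(triethylsilyl)oxy]cyclohexyl]pent-3-en-2-yl 2-methylpropanoate
Product: 22 (3R,4E)-3-[(1R,3S,4S)-3-bromo-4-chloro-4-methyl-1-[(triethylsilyl)oxy]cyclohexyl]-2,2,3-trimethylhex-4-enoic acid, via silyl ketene acetal 20 (not isolated), via trimethylsilyl ester 21 (not isolated)
Conditions: LiN(i-Pr)2, Me3SiCl, THF, −78 °C; then rt to 65 °C; 1 M HCl work-up
Reagents that add atoms: none
Why: in the Ireland–Claisen rearrangement the isobutyrate ketene acetal (no enolate geometry to control) should react through a chair transition state with the carbinol methyl pseudo-equatorial (the alternative suffers A(1,3) strain against the vinylic methyl), so the (S)-carbinol and (E)-alkene transfer chirality to the quaternary C2 (R in this compound) while forming the C2–C3 bond and an (E)-propenyl group.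

Step 15
Reactants: 22 (3R,4E)-3-[(1R,3S,4S)-3-bromo-4-chloro-4-methyl-1-[(triethylsilyl)oxy]cyclohexyl]-2,2,3-trimethylhex-4-enoic acid
Product: 24 (4R,5E)-4-[(1R,3S,4S)-3-bromo-4-chloro-4-methyl-1-[(triethylsilyl)oxy]cyclohexyl]-3,3,4-trimethylhept-5-en-2-one, via acid chloride 23 (not isolated)
Conditions: Me2C=C(Cl)NMe2, CH2Cl2, 0 °C to rt; then MeZnCl, Pd(PPh3)4 (5 mol%), THF, 0 °C to rt
Reagents that add atoms: methylzinc chloride, C[Zn]Cl
Why: neutral acid chloride formation and Negishi-type acylation should give the methyl ketone that supplies C5, since zerovalent palladium inserts into the acyl chloride far faster than into the unactivated alkyl halides of ring B.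

Step 16
Reactants: 24 (4R,5E)-4-[(1R,3S,4S)-3-bromo-4-chloro-4-methyl-1-[(triethylsilyl)oxy]cyclohexyl]-3,3,4-trimethylhept-5-en-2-one
Product: 25 (2R)-2-[(1R,3S,4S)-3-bromo-4-chloro-4-methyl-1-[(triethylsilyl)oxy]cyclohexyl]-2,3,3-trimethyl-4-oxopentanal
Conditions: O3, CH2Cl2, −78 °C; then Me2S, −78 °C to rt
Reagents that add atoms: ozone, [O-][O+]=O
Why: ozonolysis with reductive work-up should cleave the only alkene to the non-enolisable neopentyl aldehyde (future C1) and discard the propenyl terminus as acetaldehyde.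

Step 17
Reactants: 25 (2R)-2-[(1R,3S,4S)-3-bromo-4-chloro-4-methyl-1-[(triethylsilyl)oxy]cyclohexyl]-2,3,3-trimethyl-4-oxopentanal
Product: 26 (3S)-3-[(1R,3S,4S)-3-bromo-4-chloro-4-methyl-1-[(triethylsilyl)oxy]cyclohexyl]-4-hydroxy-2,2,3-trimethylcyclopentan-1-one (both C4 epimers)
Conditions: LiN(SiMe3)2, THF, −78 °C; AcOH quench at −78 °C
Reagents that add atoms: none
Why: intramolecular aldol addition (5-enolexo-exo-trig) of the only possible enolate, that of the methyl ketone, to the non-enolisable aldehyde should close ring A through the C1–C5 bond, and the carbinol configuration is unimportant because it is reset in steps 18 and 20.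

Step 18
Reactants: 26 (3S)-3-[(1R,3S,4S)-3-bromo-4-chloro-4-methyl-1-[(triethylsilyl)oxy]cyclohexyl]-4-hydroxy-2,2,3-trimethylcyclopentan-1-one
Product: 27 (4R)-4-[(1R,3S,4S)-3-bromo-4-chloro-4-methyl-1-[(triethylsilyl)oxy]cyclohexyl]-4,5,5-trimethylcyclopentane-1,3-dione
Conditions: Dess–Martin periodinane, NaHCO3, CH2Cl2, 0 °C to rt
Reagents that add atoms: none
Why: Dess–Martin oxidation of the β-hydroxy ketone should give the 1,3-dione under non-basic conditions and erase the uncontrolled carbinol centre.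

Step 19
Reactants: 27 (4R)-4-[(1R,3S,4S)-3-bromo-4-chloro-4-methyl-1-[(triethylsilyl)oxy]cyclohexyl]-4,5,5-trimethylcyclopentane-1,3-dione
Product: 28 (5R)-3-bromo-5-[(1R,3S,4S)-3-bromo-4-chloro-4-methyl-1-[(triethylsilyl)oxy]cyclohexyl]-4,4,5-trimethylcyclopent-2-en-1-one
Conditions: Ph3PBr2, Et3N, CH2Cl2, 0 °C to rt
Reagents that add atoms: dibromotriphenylphosphorane, BrP(Br)(c1ccccc1)(c1ccccc1)c1ccccc1
Why: conversion of a cyclic 1,3-dione to a β-bromo enone by O-phosphonium activation and addition–elimination of bromide is expected at the less hindered carbonyl (C4, next to CMe2), leaving the carbonyl beside the more congested C2 in place, as in the halogenation of 4,4-disubstituted cyclohexane-1,3-diones.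

Step 20
Reactants: 28 (5R)-3-bromo-5-[(1R,3S,4S)-3-bromo-4-chloro-4-methyl-1-[(triethylsilyl)oxy]cyclohexyl]-4,4,5-trimethylcyclopent-2-en-1-one
Product: 29 (1R,5S)-3-bromo-5-[(1R,3S,4S)-3-bromo-4-chloro-4-methyl-1-[(triethylsilyl)oxy]cyclohexyl]-4,4,5-trimethylcyclopent-2-en-1-ol
Conditions: NaBH4, CeCl3·7H2O, MeOH, −78 °C
Reagents that add atoms: none
Why: in this Luche 1,2-reduction hydride should attack the C1 carbonyl from the face of the C2 methyl group, away from the bulky ring B substituent, placing the hydroxyl cis to ring B (1R).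

Step 21
Reactants: 29 (1R,5S)-3-bromo-5-[(1R,3S,4S)-3-bromo-4-chloro-4-methyl-1-[(triethylsilyl)oxy]cyclohexyl]-4,4,5-trimethylcyclopent-2-en-1-ol
Product: 30 (1R,2S,4S)-4-bromo-2-[(1R,3S,4S)-3-bromo-4-chloro-4-methyl-1-[(triethylsilyl)oxy]cyclohexyl]-2,3,3-trimethylcyclopentan-1-ol
Conditions: Co(acac)2, t-BuOOH, Et3SiH, 1,4-cyclohexadiene, n-PrOH, rt
Reagents that add atoms: none
Why: in this hydrogen-atom-transfer (Mukaiyama-type) hydrogenation of an alkenyl halide the cobalt hydride should transfer H• to C5 to give the α-bromo radical at C4, which takes hydrogen from cyclohexadiene on the face away from the C1 oxygen and ring B, so bromine ends cis to both (4S, the isomer with all three substituents pseudo-equatorial), and the C–Br and C–Cl bonds are expected to persist because no low-valent metal or tin radical is present.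

Step 22
Reactants: 30 (1R,2S,4S)-4-bromo-2-[(1R,3S,4S)-3-bromo-4-chloro-4-methyl-1-[(triethylsilyl)oxy]cyclohexyl]-2,3,3-trimethylcyclopentan-1-ol
Product: 31 (1R,2S,4S)-4-bromo-2-[(1R,3S,4S)-3-bromo-4-chloro-1-hydroxy-4-methylcyclohexyl]-2,3,3-trimethylcyclopentan-1-ol (target)
Conditions: HF·pyridine, THF, 0 °C to rt
Reagents that add atoms: none
Why: fluoride-mediated desilylation under mildly acidic conditions should free the tertiary alcohol without the base-induced elimination that would threaten the alkyl bromides and the tertiary chloride.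

**Compound list**

1 | 2,2-dimethyl-1,3-dioxan-5-one | CC1(C)OCC(=O)CO1 | starting material
2 | 2,2-dimethyl-4H-1,3-dioxin-5-yl benzoate | CC1(C)OCC(OC(=O)c2ccccc2)=CO1 | intermediate
3 | 2-(benzoyloxy)acrolein (3-oxoprop-1-en-2-yl benzoate) | C=C(OC(=O)c1ccccc1)C=O | intermediate
4 | isoprene (2-methylbuta-1,3-diene) | C=CC(C)=C | starting material
5 | (R)-1-formyl-4-methylcyclohex-3-en-1-yl benzoate | O=C[C@@]1(OC(=O)c2ccccc2)CCC(C)=CC1 | intermediate
6 | (R)-1-(benzoyloxy)-4-methylcyclohex-3-ene-1-carboxylic acid | OC(=O)[C@@]1(OC(=O)c2ccccc2)CCC(C)=CC1 | intermediate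
7 | methyl (R)-1-(benzoyloxy)-4-methylcyclohex-3-ene-1-carboxylate | COC(=O)[C@@]1(OC(=O)c2ccccc2)CCC(C)=CC1 | intermediate
8 | methyl (R)-1-hydroxy-4-methylcyclohex-3-ene-1-carboxylate | COC(=O)[C@@]1(O)CCC(C)=CC1 | intermediate
9 | N-bromosuccinimide | O=C1CCC(=O)N1Br | starting material
10 | methyl (1R,3S,4S)-3-bromo-4-methyl-7-oxabicyclo[2.2.1]heptane-1-carboxylate (Br endo, anti to the O bridge) | COC(=O)[C@]12CC[C@](C)(O1)[C@@H](Br)C2 | intermediate
11 | methyl (1R,3S,4S)-3-bromo-4-chloro-1-hydroxy-4-methylcyclohexane-1-carboxylate | COC(=O)[C@@]1(O)CC[C@](C)(Cl)[C@@H](Br)C1 | intermediate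
12 | methyl (1R,3S,4S)-3-bromo-4-chloro-4-methyl-1-[(triethylsilyl)oxy]cyclohexane-1-carboxylate | COC(=O)[C@@]1(O[Si](CC)(CC)CC)CC[C@](C)(Cl)[C@@H](Br)C1 | intermediate
13 | (1R,3S,4S)-3-bromo-4-chloro-N-methoxy-N,4-dimethyl-1-[(triethylsilyl)oxy]cyclohexane-1-carboxamide | CON(C)C(=O)[C@@]1(O[Si](CC)(CC)CC)CC[C@](C)(Cl)[C@@H](Br)C1 | intermediate
14 | 1-[(1R,3S,4S)-3-bromo-4-chloro-4-methyl-1-[(triethylsilyl)oxy]cyclohexyl]ethan-1-one | CC(=O)[C@@]1(O[Si](CC)(CC)CC)CC[C@](C)(Cl)[C@@H](Br)C1 | intermediate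
15 | 2-[(1R,3S,4S)-3-bromo-4-chloro-4-methyl-1-[(triethylsilyl)oxy]cyclohexyl]pent-3-en-2-ol (C2 epimers, alkene isomers) | CC=CC(C)(O)[C@@]1(O[Si](CC)(CC)CC)CC[C@](C)(Cl)[C@@H](Br)C1 | intermediate
16 | (3E)-4-[(1R,3S,4S)-3-bromo-4-chloro-4-methyl-1-[(triethylsilyl)oxy]cyclohexyl]pent-3-en-2-one | CC(=O)/C=C(\C)[C@@]1(O[Si](CC)(CC)CC)CC[C@](C)(Cl)[C@@H](Br)C1 | intermediate
17 | (2S,3E)-4-[(1R,3S,4S)-3-bromo-4-chloro-4-methyl-1-[(triethylsilyl)oxy]cyclohexyl]pent-3-en-2-ol | C[C@H](O)/C=C(\C)[C@@]1(O[Si](CC)(CC)CC)CC[C@](C)(Cl)[C@@H](Br)C1 | intermediate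
18 | 2-methylpropanoyl chloride | CC(C)C(Cl)=O | starting material
19 | (2S,3E)-4-[(1R,3S,4S)-3-bromo-4-chloro-4-methyl-1-[(triethylsilyl)oxy]cyclohexyl]pent-3-en-2-yl 2-methylpropanoate | C[C@H](OC(=O)C(C)C)/C=C(\C)[C@@]1(O[Si](CC)(CC)CC)CC[C@](C)(Cl)[C@@H](Br)C1 | intermediate
20 | trimethylsilyl ketene acetal of 19, {[1-({(2S,3E)-4-[(1R,3S,4S)-3-bromo-4-chloro-4-methyl-1-[(triethylsilyl)oxy]cyclohexyl]pent-3-en-2-yl}oxy)-2-methylprop-1-en-1-yl]oxy}trimethylsilane | C[C@H](OC(O[Si](C)(C)C)=C(C)C)/C=C(\C)[C@@]1(O[Si](CC)(CC)CC)CC[C@](C)(Cl)[C@@H](Br)C1 | intermediate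
21 | trimethylsilyl (3R,4E)-3-[(1R,3S,4S)-3-bromo-4-chloro-4-methyl-1-[(triethylsilyl)oxy]cyclohexyl]-2,2,3-trimethylhex-4-enoate | C/C=C/[C@](C)(C(C)(C)C(=O)O[Si](C)(C)C)[C@@]1(O[Si](CC)(CC)CC)CC[C@](C)(Cl)[C@@H](Br)C1 | intermediate
22 | (3R,4E)-3-[(1R,3S,4S)-3-bromo-4-chloro-4-methyl-1-[(triethylsilyl)oxy]cyclohexyl]-2,2,3-trimethylhex-4-enoic acid | C/C=C/[C@](C)(C(C)(C)C(O)=O)[C@@]1(O[Si](CC)(CC)CC)CC[C@](C)(Cl)[C@@H](Br)C1 | intermediate
23 | (3R,4E)-3-[(1R,3S,4S)-3-bromo-4-chloro-4-methyl-1-[(triethylsilyl)oxy]cyclohexyl]-2,2,3-trimethylhex-4-enoyl chloride | C/C=C/[C@](C)(C(C)(C)C(Cl)=O)[C@@]1(O[Si](CC)(CC)CC)CC[C@](C)(Cl)[C@@H](Br)C1 | intermediate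
24 | (4R,5E)-4-[(1R,3S,4S)-3-bromo-4-chloro-4-methyl-1-[(triethylsilyl)oxy]cyclohexyl]-3,3,4-trimethylhept-5-en-2-one | C/C=C/[C@](C)(C(C)(C)C(C)=O)[C@@]1(O[Si](CC)(CC)CC)CC[C@](C)(Cl)[C@@H](Br)C1 | intermediate
25 | (2R)-2-[(1R,3S,4S)-3-bromo-4-chloro-4-methyl-1-[(triethylsilyl)oxy]cyclohexyl]-2,3,3-trimethyl-4-oxopentanal | O=C[C@](C)(C(C)(C)C(C)=O)[C@@]1(O[Si](CC)(CC)CC)CC[C@](C)(Cl)[C@@H](Br)C1 | intermediate
26 | (3S)-3-[(1R,3S,4S)-3-bromo-4-chloro-4-methyl-1-[(triethylsilyl)oxy]cyclohexyl]-4-hydroxy-2,2,3-trimethylcyclopentan-1-one (both C4 epimers) | OC1CC(=O)C(C)(C)[C@]1(C)[C@@]1(O[Si](CC)(CC)CC)CC[C@](C)(Cl)[C@@H](Br)C1 | intermediate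
27 | (4R)-4-[(1R,3S,4S)-3-bromo-4-chloro-4-methyl-1-[(triethylsilyl)oxy]cyclohexyl]-4,5,5-trimethylcyclopentane-1,3-dione | O=C1CC(=O)C(C)(C)[C@]1(C)[C@@]1(O[Si](CC)(CC)CC)CC[C@](C)(Cl)[C@@H](Br)C1 | intermediate
28 | (5R)-3-bromo-5-[(1R,3S,4S)-3-bromo-4-chloro-4-methyl-1-[(triethylsilyl)oxy]cyclohexyl]-4,4,5-trimethylcyclopent-2-en-1-one | O=C1C=C(Br)C(C)(C)[C@]1(C)[C@@]1(O[Si](CC)(CC)CC)CC[C@](C)(Cl)[C@@H](Br)C1 | intermediate
29 | (1R,5S)-3-bromo-5-[(1R,3S,4S)-3-bromo-4-chloro-4-methyl-1-[(triethylsilyl)oxy]cyclohexyl]-4,4,5-trimethylcyclopent-2-en-1-ol | O[C@@H]1C=C(Br)C(C)(C)[C@]1(C)[C@@]1(O[Si](CC)(CC)CC)CC[C@](C)(Cl)[C@@H](Br)C1 | intermediate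
30 | (1R,2S,4S)-4-bromo-2-[(1R,3S,4S)-3-bromo-4-chloro-4-methyl-1-[(triethylsilyl)oxy]cyclohexyl]-2,3,3-trimethylcyclopentan-1-ol | CC1(C)[C@@H](Br)C[C@@H](O)[C@@]1(C)[C@@]1(O[Si](CC)(CC)CC)CC[C@](C)(Cl)[C@@H](Br)C1 | intermediate
31 | (1R,2S,4S)-4-bromo-2-[(1R,3S,4S)-3-bromo-4-chloro-1-hydroxy-4-methylcyclohexyl]-2,3,3-trimethylcyclopentan-1-ol | CC1(C)[C@@H](Br)C[C@@H](O)[C@@]1(C)[C@@]1(O)CC[C@](C)(Cl)[C@@H](Br)C1 | target

**Step count and risks**

Total step count: 22. Longest linear sequence: 22 steps (1 to 31; the route is fully linear).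

Steps most likely to fail:

Step 7 (proposed new method). The ionisation may leave the intended course: proton loss from the C4' cation, chloride entering at C5' with bromine shifting to C4', or re-ionisation of the tertiary chloride once formed. The fallback sets out from 8 and returns at 12 and uses known chemistry only. The tertiary alcohol is silylated (Et3SiOTf, 2,6-lutidine) to methyl (R)-4-methyl-1-[(triethylsilyl)oxy]cyclohex-3-ene-1-carboxylate F1. The alkene is then bromochlorinated directly with tetrabutylammonium dichlorobromate (Bu4NBrCl2, CH2Cl2, 0 °C; anti addition, chlorine at the tertiary carbon). With two groups of similar size on C1' neither alkene face is favoured, so 12 is expected together with its diastereomer methyl (1R,3R,4R)-3-bromo-4-chloro-4-methyl-1-[(triethylsilyl)oxy]cyclohexane-1-carboxylate F2, from which it is separated by chromatography.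

Step 14. The [3,3] shift must join a fully substituted ketene acetal carbon to an alkene carbon flanked by the C1' silyloxy centre. If it is too slow, the ketene acetal may decompose instead (C-silylation, loss of the allylic carboxylate). The fallback sets out from 17 and returns at 22. Acylation with propanoyl chloride gives (2S,3E)-4-[(1R,3S,4S)-3-bromo-4-chloro-4-methyl-1-[(triethylsilyl)oxy]cyclohexyl]pent-3-en-2-yl propanoate F3. Ireland–Claisen rearrangement of its less substituted ketene acetal, with the same chair-controlled chirality transfer, gives (3R,4E)-3-[(1R,3S,4S)-3-bromo-4-chloro-4-methyl-1-[(triethylsilyl)oxy]cyclohexyl]-2,3-dimethylhex-4-enoic acid F4 (C2 epimers, of no consequence). α-Methylation of the carboxylic acid dianion (LiN(i-Pr)2, then MeI) then completes the gem-dimethyl group and gives 22.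

Step 21. Hydrogen may be delivered to the C4 radical from the wrong face, or the vinylic bromine may be lost if hydrogen adds with the opposite regiochemistry. The fallback sets out from 28 and returns at 30 and replaces radical, kinetic control by ionic, thermodynamic control. Palladium-catalysed formate reduction of the vinylogous acyl bromide (Pd(OAc)2, PPh3, HCO2H, Et3N) gives (5R)-5-[(1R,3S,4S)-3-bromo-4-chloro-4-methyl-1-[(triethylsilyl)oxy]cyclohexyl]-4,4,5-trimethylcyclopent-2-en-1-one F5. Reversible conjugate addition of HBr (HBr in AcOH, 0 °C) gives (3S,5R)-3-bromo-5-[(1R,3S,4S)-3-bromo-4-chloro-4-methyl-1-[(triethylsilyl)oxy]cyclohexyl]-4,4,5-trimethylcyclopentan-1-one F6; its cis isomer is the one in which bromine and the large C2 substituent can both be pseudo-equatorial. Luche reduction from the face of the C2 methyl group, as in step 20, then gives 30.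

Further compounds
F1 | step 7 | methyl (R)-4-methyl-1-[(triethylsilyl)oxy]cyclohex-3-ene-1-carboxylate | COC(=O)[C@@]1(O[Si](CC)(CC)CC)CCC(C)=CC1
F2 | step 7 | methyl (1R,3R,4R)-3-bromo-4-chloro-4-methyl-1-[(triethylsilyl)oxy]cyclohexane-1-carboxylate | COC(=O)[C@@]1(O[Si](CC)(CC)CC)CC[C@@](C)(Cl)[C@H](Br)C1
F3 | step 14 | (2S,3E)-4-[(1R,3S,4S)-3-bromo-4-chloro-4-methyl-1-[(triethylsilyl)oxy]cyclohexyl]pent-3-en-2-yl propanoate | C[C@H](OC(=O)CC)/C=C(\C)[C@@]1(O[Si](CC)(CC)CC)CC[C@](C)(Cl)[C@@H](Br)C1
F4 | step 14 | (3R,4E)-3-[(1R,3S,4S)-3-bromo-4-chloro-4-methyl-1-[(triethylsilyl)oxy]cyclohexyl]-2,3-dimethylhex-4-enoic acid (C2 epimers) | C/C=C/[C@](C)(C(C)C(O)=O)[C@@]1(O[Si](CC)(CC)CC)CC[C@](C)(Cl)[C@@H](Br)C1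
F5 | step 21 | (5R)-5-[(1R,3S,4S)-3-bromo-4-chloro-4-methyl-1-[(triethylsilyl)oxy]cyclohexyl]-4,4,5-trimethylcyclopent-2-en-1-one | O=C1C=CC(C)(C)[C@]1(C)[C@@]1(O[Si](CC)(CC)CC)CC[C@](C)(Cl)[C@@H](Br)C1
F6 | step 21 | (3S,5R)-3-bromo-5-[(1R,3S,4S)-3-bromo-4-chloro-4-methyl-1-[(triethylsilyl)oxy]cyclohexyl]-4,4,5-trimethylcyclopentan-1-one | O=C1C[C@H](Br)C(C)(C)[C@]1(C)[C@@]1(O[Si](CC)(CC)CC)CC[C@](C)(Cl)[C@@H](Br)C1
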